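(The numbers in the tables were computed for substances that don't exist.)

I counted every substrate molecule charged as still substrate of one hand or the other, or as product of one hand or the other, and in a closed flask that sum stays the charge. So I followed one molecule to its fork, where the single-handed free catalyst turned it into left-handed or right-handed product.

all flasks: left-handed substrate 0.10 M; right-handed substrate 0.10 M; free catalyst 0.10 mM

| flask | solid reagent | impurity | remark | time |
|---|---|---|---|---|
| birch | 0.20 M | 30 µM | run made earlier |  |
| alder | 0.20 M | 68 µM | run made earlier |  |
| flask | 0.200 M | 45 µM |  | 50 h |

| run | time / h | left-handed product / % | right-handed product / % |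
|---|---|---|---|
| birch | 3.00 | 0 | 0 |
| birch | 10.0 | 5.0 | 0.5 |
| birch | 15.0 | 9.9 | 1.2 |
| birch | 25.0 | 18.0 | 1.2 |
| birch | 40.0 | 30.0 | 3.7 |
| birch | 50.0 | 38.1 | 5.2 |
| birch | 60.0 | 44.9 | 5.2 |
| alder | 8.00 | 1.8 | 0 |
| alder | 15.0 | 5.6 | 0.5 |
| alder | 25.0 | 10.1 | 1.8 |
| alder | 30.0 | 12.7 | 1.8 |
| alder | 40.0 | 18.3 | 2.0 |
| alder | 48.0 | 22.4 | 3.0 |
| alder | 60.0 | 27.6 | 4.4 |

(readings scatter by 0.5 percentage points)

- free catalyst is single-handed; left-handed substrate and right-handed substrate are mirror images of each other, charged as a racemate, each of them at the stated concentration
- given per volume of solution although it is solid: solid reagent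
- at the start none of the solid reagent is in solution
- an excess is below zero if the other one leads

- left-handed product and right-handed product together, in percent of the left-handed substrate and right-handed substrate charged together, at 50 h
- excess of left-handed product over right-handed product in the product at 50 h
- whether the exchange between left-handed substrate and right-handed substrate keeps pace with the reaction: how far the product's excess at 50 h gets from its value without exchange to its value with instant exchange (above 80% keeps pace, below 20% hardly takes part, else lags behind)

The last three readings of birch and alder, summed, gave a ratio of left-handed to right-handed product of 7.71. I read this as the fork ratio, left-handed product made per right-handed product while the two substrates stand equal, the selectivity factor. If they stay equal, the product's excess is the ratio less one over the ratio plus one, which I reckoned as 77.1%.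

The ladder began with the lag: birch showed nothing at 3.00 h, and the forecast put the lag at about 4.5 h. At the top stood the time to use the whole charge at the late pace, 113 h in birch and 174 h in alder. The exchange I could bound from one side. Without it, subtraction from the half charged gives birch at 60.0 h 5.10% left-handed substrate against 44.8% right-handed, and my ratio times these two amounts reckons the gain of left-handed product there at 0.878 times the gain of right-handed product. Yet from 40.0 h on, birch gained 15 percentage points left-handed product and 1.5 points right-handed, far more left than right, each reading scattering by 0.5 points. So I placed the time of the exchange below those two times of turnover, without a figure for it.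

The forecast gave 36.5% (34.5% to 38.5%), 77% (72% to 81%) and keeps pace: “It keeps pace, though the noise leaves some doubt.”

The flask gave 37.4%, 77.7% and keeps pace, 96% of the way.

    partner + free catalyst + left-handed substrate → free catalyst + left-handed product (k = 2.50 M⁻² s⁻¹)
    partner + free catalyst + right-handed substrate → free catalyst + right-handed product (k = 0.310 M⁻² s⁻¹)
    left-handed substrate ⇌ right-handed substrate (k = 1.50 × 10⁻⁴ s⁻¹)
    solid reagent ⇌ partner, rate k4*(cs4 - [partner]) while solid is left; crystals form when [partner] > cs4 (solubility = 0.0950 M, k = 1.60 × 10⁻⁵ s⁻¹)
    free catalyst + impurity → spent catalyst (k = 38.0 M⁻¹ s⁻¹)
    free catalyst ⇌ dormant form (K = 0.540, k = 6.30 × 10⁻⁶ s⁻¹)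

At 50.0 h the flask held 33.2% left-handed and 4.17% right-handed product, a ratio of 7.96 beside my read 7.71. Its substrates stood at 31.0% and 31.6%, although subtraction without crossing leaves 16.8% left-handed. The neighbouring flask, charged with 4.0 × 10⁻⁴ M of free catalyst and otherwise like the flask, reached 79.3% at the same time. Its 70.2% of left-handed product exceeded the left-handed half of the charge by 20 points, and against 9.10% right-handed that is a ratio of 7.72. The ratio I had read gives 77.1%, and the neighbouring flask stood at 77.1%.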